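The oxolane hides a C2-symmetric dimer. Across the C3–C4 bond the pairs C2/C1′ (C1′ = side-chain carbinol carbon), C3/C4 and ketone carbon/C5 bear identical aryl groups and identical configurations, so both halves descend from one isoliquiritigenin epoxide. Everything rests on cutting C3–C4 and O1–C5. In the key step the epoxy ketone is opened by single-electron transfer to an O1–C2–C3 β-oxido α-keto radical. This radical adds to the C4=C5 bond of the bis-silylated Z-enol ether made from the same epoxide. Radical–polar crossover and alkoxide capture close the ring as a C5 silyl ketal, set C3 and C4, and leave the halves differentiated. Hydride delivery then sets C5.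

Key step: step 6

Remark on numbering (target numbering throughout): oxolane O1, C2 (4-oxygenated aryl), C3 (aroyl), C4 (side chain, carbinol carbon C1′), C5 (2,4-dioxygenated aryl). Bn = benzyl, TBS = tert-butyldimethylsilyl, PTH = 10-phenylphenothiazine.
Assumption: the configuration at the ketal carbon C5 of 10 (and at the ketal carbons of F2 and F3) is left open in name and SMILES, because both epimers ionise to the same planar oxocarbenium ion.

Step 1
Reactants: 1 2′,4′-dihydroxyacetophenone
Product: 2 2′,4′-bis(benzyloxy)acetophenone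
Conditions: BnBr (2.4 equiv), K2CO3, cat. KI, DMF, 80 °C
Reagents that add atoms: benzyl bromide, BrCc1ccccc1
Why: Williamson ether synthesis; heating in DMF should also alkylate the hydrogen-bonded 2′-OH.

Step 2
Reactants: 2 2′,4′-bis(benzyloxy)acetophenone; 3 4-(benzyloxy)benzaldehyde
Product: 4 (E)-tri-O-benzylisoliquiritigenin
Conditions: KOH, EtOH/THF, rt
Reagents that add atoms: none
Why: Claisen–Schmidt condensation of the only enolisable partner with a non-enolisable aldehyde should give the conjugated E-enone under thermodynamic control.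

Step 3
Reactants: 4 (E)-tri-O-benzylisoliquiritigenin
Product: 5 (2R,3S)-trans-epoxy ketone
Conditions: poly-L-leucine, urea–H2O2, DBU, THF, rt
Reagents that add atoms: urea–hydrogen peroxide (oxygen source), OO.NC(N)=O
Why: Juliá–Colonna epoxidation (Weitz–Scheffer hydroperoxide addition within the helical peptide) is established for polyoxygenated chalcones, and the L-polymer is the one expected to give the (2R,3S)-epoxide, whose benzylic C–O centre becomes both C2 and C1′.

Step 4
Reactants: 5 (2R,3S)-trans-epoxy ketone
Product: 6 (R)-β-hydroxy ketone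
Conditions: SmI2 (2.2 equiv), THF/MeOH, −90 °C
Reagents that add atoms: none
Why: Samarium diiodide reduction of an α,β-epoxy ketone in the presence of MeOH replaces only the Cα–O bond by C–H, so the benzylic C–O centre is untouched (S to R is only a change of CIP ranking), and the low temperature should suppress retro-aldol cleavage and dehydration.

Step 5
Reactants: 6 (R)-β-hydroxy ketone
Product: 7 (1Z,3R)-bis(silyloxy)propene (silyl ether plus silyl enol ether)
Conditions: TBSOTf (2.6 equiv), Et3N, CH2Cl2, 0 °C to rt
Reagents that add atoms: tert-butyldimethylsilyl triflate, CC(C)(C)[Si](C)(C)OS(=O)(=O)C(F)(F)F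
Why: Soft enolisation/silylation protects the alcohol and converts the aryl ketone into its silyl enol ether without a free enolate (no E1cB loss of the β-oxygen), and the Z isomer is favoured because it avoids the clash of the aryl group with the C4 substituent.

Step 6
Reactants: 5 (2R,3S)-trans-epoxy ketone; 7 (1Z,3R)-bis(silyloxy)propene
Product: 10 oxolane C5 silyl ketal (2R,3R,4R,1′R; C5 open), via ring-opened radical anion 8 (not isolated), via alkoxide silyloxocarbenium zwitterion 9 (not isolated)
Conditions: PTH (5 mol %), 390 nm LEDs, degassed MeCN/CH2Cl2, rt, 7 in 1.5-fold excess, no salt or protic additive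
Reagents that add atoms: none
Why: Proposed new method: photoexcited PTH (E* ca. −2.1 V vs SCE) reduces the aryl ketone of 5, the ketyl cleaves its Cα–O bond to radical anion 8, the electrophilic C3 radical adds to the electron-rich C4 of 7 (C3–C4 bond), and one-electron oxidation of the adduct by the PTH radical cation gives zwitterion 9, whose alkoxide O1 attacks C5 (O1–C5 bond), so the cycle is redox-neutral and every atom of 5 and 7 ends up in 10. The closest known reaction types are the visible-light reductive opening of chalcone epoxides with interception of the α-keto radical by allyl sulfones, the photoredox alkylation of silyl enol ethers by α-carbonyl radicals, and the radical redox-relay [3+2] cycloadditions of N-acylaziridines or aryl cyclopropyl ketones with alkenes. The oxolane closes in a 5-exo-trig mode (O1 onto the C5=O+ bond). C2 and C1′ are carried in unchanged from 5 and 7; C3 is set by attack on the unchelated radical anti to the C2 aryl group (C2–H in the plane of the radical, C–O− turned away from the carbonyl dipole, no Lewis-acidic cation present); C4 is set by attack on the Z-enol ether anti to the C1′ aryl group with C1′–H held inside by A(1,3) strain against the cis OTBS group; C5 is left undefined because step 7 erases it. The step needs cross- over homo-coupling and differentiation of two near-identical halves, which the substrates secure because only 5 accepts an electron, only 7 is a nucleophilic alkene and only O1 is unprotected, so the C1′ oxygen stays silylated and the second ketone stays free. Because both partners come from the same enantioenriched epoxide, pairs containing the minor enantiomer end as separable diastereomers, which should raise the enantiopurity of 10.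

Step 7
Reactants: 10 oxolane C5 silyl ketal
Product: 12 hexa-O-benzyl oxolane C1′ silyl ether (2R,3R,4S,5R,1′R; 4S only by CIP ranking of silicon), via cyclic oxocarbenium ion 11 (not isolated)
Conditions: Et3SiH (3 equiv), BF3·OEt2 (1.2 equiv), CH2Cl2, −78 °C
Reagents that add atoms: none
Why: In this Lewis acid/silane ionic reduction of a cyclic ketal (silyl ketals are the species through which reductive cyclisations of γ-hydroxy ketones run), loss of the anomeric silyloxy group gives planar 11, and hydride should reach C5 from the face anti to the C4 and C3 substituents, making H5 cis to H4 and the C5 aryl group cis to the side chain.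

Step 8
Reactants: 12 hexa-O-benzyl oxolane C1′ silyl ether
Product: 13 hexa-O-benzyl ether of the target (2R,3R,4R,5R,1′R)
Conditions: HF·pyridine, pyridine/THF, 0 °C to rt
Reagents that add atoms: none
Why: Fluoride-mediated silyl ether cleavage in a buffered, non-basic medium should avoid enolisation at C3 and β-elimination of O1.

Step 9
Reactants: 13 hexa-O-benzyl ether of the target
Product: 14 target CNP0244141.1
Conditions: H2 (1 atm), 10% Pd/C, EtOAc/EtOH, rt, stopped when debenzylation is complete
Reagents that add atoms: none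
Why: Catalytic hydrogenolysis of six aryl benzyl ethers under neutral conditions should be faster than cleavage of the dialkyl benzylic C–O bonds and leaves the ketone and all five stereocentres untouched.

Compound list
1 | 2′,4′-dihydroxyacetophenone | CC(=O)c1ccc(O)cc1O | starting material
2 | 2′,4′-bis(benzyloxy)acetophenone | CC(=O)c1ccc(OCc2ccccc2)cc1OCc1ccccc1 | intermediate
3 | 4-(benzyloxy)benzaldehyde | O=Cc1ccc(OCc2ccccc2)cc1 | starting material
4 | (E)-1-[2,4-bis(benzyloxy)phenyl]-3-[4-(benzyloxy)phenyl]prop-2-en-1-one | O=C(/C=C/c1ccc(OCc2ccccc2)cc1)c1ccc(OCc2ccccc2)cc1OCc1ccccc1 | intermediate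
5 | [2,4-bis(benzyloxy)phenyl]{(2R,3S)-3-[4-(benzyloxy)phenyl]oxiran-2-yl}methanone | O=C(c1ccc(OCc2ccccc2)cc1OCc1ccccc1)[C@@H]1O[C@H]1c1ccc(OCc2ccccc2)cc1 | intermediate
6 | (R)-1-[2,4-bis(benzyloxy)phenyl]-3-[4-(benzyloxy)phenyl]-3-hydroxypropan-1-one | O[C@H](CC(=O)c1ccc(OCc2ccccc2)cc1OCc1ccccc1)c1ccc(OCc2ccccc2)cc1 | intermediate
7 | (1Z,3R)-1-[2,4-bis(benzyloxy)phenyl]-3-[4-(benzyloxy)phenyl]-1,3-bis(tert-butyldimethylsilyloxy)prop-1-ene | CC(C)(C)[Si](C)(C)O/C(=C\[C@@H](O[Si](C)(C)C(C)(C)C)c1ccc(OCc2ccccc2)cc1)c1ccc(OCc2ccccc2)cc1OCc1ccccc1 | intermediate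
8 | ring-opened radical anion of 5 (β-oxido α-keto radical, radical at C3) | [O-][C@H]([CH]C(=O)c1ccc(OCc2ccccc2)cc1OCc1ccccc1)c1ccc(OCc2ccccc2)cc1 | intermediate
9 | open-chain zwitterion (O1 alkoxide, C5 silyloxocarbenium, C3–C4 bond in place) | [O-][C@@H](c1ccc(OCc2ccccc2)cc1)[C@H](C(=O)c1ccc(OCc2ccccc2)cc1OCc1ccccc1)[C@H]([C@@H](O[Si](C)(C)C(C)(C)C)c1ccc(OCc2ccccc2)cc1)C(c1ccc(OCc2ccccc2)cc1OCc1ccccc1)=[O+][Si](C)(C)C(C)(C)C | intermediate
10 | [2,4-bis(benzyloxy)phenyl]{(2R,3R,4R)-5-[2,4-bis(benzyloxy)phenyl]-2-[4-(benzyloxy)phenyl]-4-{(R)-[4-(benzyloxy)phenyl](TBSO)methyl}-5-(TBSO)oxolan-3-yl}methanone, C5 open | O=C(c1ccc(OCc2ccccc2)cc1OCc1ccccc1)[C@@H]1[C@H]([C@@H](O[Si](C)(C)C(C)(C)C)c2ccc(OCc3ccccc3)cc2)C(O[Si](C)(C)C(C)(C)C)(c2ccc(OCc3ccccc3)cc2OCc2ccccc2)O[C@H]1c1ccc(OCc2ccccc2)cc1 | intermediate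
11 | cyclic C5=O1 oxocarbenium ion derived from 10 | O=C(c1ccc(OCc2ccccc2)cc1OCc1ccccc1)[C@@H]1[C@H]([C@@H](O[Si](C)(C)C(C)(C)C)c2ccc(OCc3ccccc3)cc2)C(c2ccc(OCc3ccccc3)cc2OCc2ccccc2)=[O+][C@H]1c1ccc(OCc2ccccc2)cc1 | intermediate
12 | [2,4-bis(benzyloxy)phenyl]{(2R,3R,4S,5R)-5-[2,4-bis(benzyloxy)phenyl]-2-[4-(benzyloxy)phenyl]-4-{(R)-[4-(benzyloxy)phenyl](TBSO)methyl}oxolan-3-yl}methanone | O=C(c1ccc(OCc2ccccc2)cc1OCc1ccccc1)[C@@H]1[C@H]([C@@H](O[Si](C)(C)C(C)(C)C)c2ccc(OCc3ccccc3)cc2)[C@H](c2ccc(OCc3ccccc3)cc2OCc2ccccc2)O[C@H]1c1ccc(OCc2ccccc2)cc1 | intermediate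
13 | [2,4-bis(benzyloxy)phenyl]{(2R,3R,4R,5R)-5-[2,4-bis(benzyloxy)phenyl]-2-[4-(benzyloxy)phenyl]-4-{(R)-[4-(benzyloxy)phenyl](hydroxy)methyl}oxolan-3-yl}methanone | O=C(c1ccc(OCc2ccccc2)cc1OCc1ccccc1)[C@@H]1[C@H]([C@@H](O)c2ccc(OCc3ccccc3)cc2)[C@H](c2ccc(OCc3ccccc3)cc2OCc2ccccc2)O[C@H]1c1ccc(OCc2ccccc2)cc1 | intermediate
14 | (2,4-dihydroxyphenyl){(2R,3R,4R,5R)-5-(2,4-dihydroxyphenyl)-4-[(R)-hydroxy(4-hydroxyphenyl)methyl]-2-(4-hydroxyphenyl)oxolan-3-yl}methanone | O=C(c1ccc(O)cc1O)[C@@H]1[C@H]([C@@H](O)c2ccc(O)cc2)[C@H](c2ccc(O)cc2O)O[C@H]1c1ccc(O)cc1 | target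

Total step count: 9. Longest linear sequence: 9 steps (1 → 2 → 4 → 5 → 6 → 7 → 10 → 12 → 13 → 14); epoxide 5 enters twice, once as such and once by way of 7.

Steps most likely to fail

1. Step 6 (proposed new method). The hindered secondary radical may add too slowly to the trisubstituted enol ether. Hydrogen abstraction, isomerisation of the epoxy ketone to the 1,3-diketone, or erosion of facial control at C3 could then take over. The fallback uses known chemistry, sets out from 7 and returns at 12.
 - Oxidative homocoupling of 7 with ceric ammonium nitrate/NaHCO3 in MeCN is the established dimerisation of aryl ketone silyl enol ethers to 1,4-diketones. The same A(1,3) control operates at both termini. It should give the C2-symmetric bis(silyloxy) 1,4-diketone F1.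
 - The two silyl ethers of F1 are homotopic. HF·pyridine run to partial conversion, with F1 recycled, can therefore give only one mono-alcohol, which closes to the cyclic hemiketal F2.
 - Et3SiH/BF3·OEt2 at −78 °C then gives 12.

2. Step 7. Ionisation may occur on the endocyclic side, followed by reduction of the acyclic silyloxocarbenium ion. Alternatively, hydride may be delivered to the wrong face of 11 under the influence of the C2 aryl group or of the neighbouring ketone. The fallback sets out from 10 and returns at 13.
 - AcOH-buffered TBAF removes both silyl groups, and the two γ-hydroxy ketone units close to the cis-fused 3,7-dioxabicyclo[3.3.0]octane bis-hemiketal F3, with the C2 and C1′ aryl groups exo.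
 - In this bowl, one equivalent of Et3SiH with BF3·OEt2 at −78 °C can reach the oxocarbenium carbon only from the convex face, which is the face of H3 and H4.
 - The two hemiketals are homotopic, and the remaining one opens on work-up to the hydroxy ketone 13.

3. Step 9. Over-reduction is the risk: hydrogenolysis of the benzylic C–O bonds at C1′, C2 or C5 once the electron-rich phenols are unveiled. The fallback sets out from 12 and returns at 14 by inverting the last two operations.
 - Hydrogenolysis of 12 gives the hexaphenol C1′ silyl ether F4, in which the most labile carbinol C–O bond is still masked and shielded.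
 - Et3N·3HF in MeCN then frees the alcohol to give 14.

Further compounds
F1 | step 6 | (2R,3R)-1,4-bis[2,4-bis(benzyloxy)phenyl]-2,3-bis{(R)-[4-(benzyloxy)phenyl](TBSO)methyl}butane-1,4-dione | O=C(c1ccc(OCc2ccccc2)cc1OCc1ccccc1)[C@@H]([C@@H](O[Si](C)(C)C(C)(C)C)c1ccc(OCc2ccccc2)cc1)[C@H]([C@@H](O[Si](C)(C)C(C)(C)C)c1ccc(OCc2ccccc2)cc1)C(=O)c1ccc(OCc2ccccc2)cc1OCc1ccccc1
F2 | step 6 | C5 hemiketal analogue of 10 (C5–OH in place of C5–OTBS, C5 open) | O=C(c1ccc(OCc2ccccc2)cc1OCc1ccccc1)[C@@H]1[C@H]([C@@H](O[Si](C)(C)C(C)(C)C)c2ccc(OCc3ccccc3)cc2)C(O)(c2ccc(OCc3ccccc3)cc2OCc2ccccc2)O[C@H]1c1ccc(OCc2ccccc2)cc1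
F3 | step 7 | cis-fused tetraaryl-3,7-dioxabicyclo[3.3.0]octane bis-hemiketal (ketal carbons open) | OC1(c2ccc(OCc3ccccc3)cc2OCc2ccccc2)O[C@@H](c2ccc(OCc3ccccc3)cc2)[C@H]2[C@@H]1[C@H](c1ccc(OCc3ccccc3)cc1)OC2(O)c1ccc(OCc2ccccc2)cc1OCc1ccccc1
F4 | step 9 | C1′-O-TBS ether of the target | O=C(c1ccc(O)cc1O)[C@@H]1[C@H]([C@@H](O[Si](C)(C)C(C)(C)C)c2ccc(O)cc2)[C@H](c2ccc(O)cc2O)O[C@H]1c1ccc(O)cc1
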